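## Retrosynthetic overview

1. Numbering used: ring A = C1–C2–C3(OH)–C4(CH3, side chain)–C5(H)–C10(CH3); ring B = C5–C6–C7–C8(=CH2)–C9(CH2–pyranone)–C10. The target is read as the cis-fused (3S,4R,5R,9S,10S) isomer.
2. End game: C3–OH from the C3 ketone; formate from the tertiary alcohol; C8=CH2 from a C8 ketone (from C8–OSi); C9–CH2–pyranone by hydroboration of a C9 exocyclic alkene and B-alkyl Suzuki–Miyaura coupling with an iodopyranone; C4–CH3 by enolate methylation.
3. Key disconnection: C1–C2 and C5–C10, by an intramolecular Diels–Alder reaction of an open-chain triene. The 2-silyloxydiene C2=C3(OSi)–C4=C5 and the isopropenyl ketone C1=C10–C9=O are joined by C6–C7–C8, so rings A and B close together.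
4. Enabling feature: in ring A the C3 oxygen sits next to the quaternary C4 (a 2-silyloxydiene that ends as the C3 enol ether needed for C4 alkylation). In ring B, C9 flanks the quaternary C10 (C9 can be the ketone that activates C10=C1). The cis C5–C10 fusion bond is bridged by the four carbons C6–C9, which makes the precursor a 1,7,9-decatrien-3-one whose endo mode gives the cis-decalin.
5. Stereocontrol and ring order: one bought stereocentre (C8–O, from methyl (R)-glycidate) steers C5 and C10 in the cycloaddition; C4, C9 and C3 follow by delivery of CH3, H and H to the convex face, and C8 is then erased as the exocyclic alkene. Rings A and B form together in step 9; the pyranone ring is made separately (step 12) and joined in step 15.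

Key step: step 9

Remark: α denotes the face of C5–H and C10–CH3 (the convex face of the cis-decalin) and β the concave face, which carries the C4 side chain, the C9–CH2 group and C3–OH in the target.

## Route

Step 1
Reactants: 1 methyl (R)-oxirane-2-carboxylate
Product: 2 methyl (R)-2-hydroxyhex-5-enoate
Conditions: CH2=CHCH2MgBr, CuBr·SMe2 (10 mol%), THF, −78 °C; aq. NH4Cl
Reagents that add atoms: allylmagnesium bromide, C=CC[Mg]Br
Why: Copper-catalysed SN2 opening of the epoxide at its unsubstituted carbon (organocuprate epoxide opening) should outrun addition to the ester at −78 °C and leaves the C–O stereocentre, the future C8, untouched.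

Step 2
Reactants: 2 methyl (R)-2-hydroxyhex-5-enoate
Product: 3 methyl (R)-2-[(tert-butyldimethylsilyl)oxy]hex-5-enoate
Conditions: TBSCl, imidazole, DMF, rt
Reagents that add atoms: tert-butyldimethylsilyl chloride, CC(C)(C)[Si](C)(C)Cl
Why: Standard silylation of a secondary alcohol, which blocks later oxa-Michael addition of this oxygen to the enone made in step 7.

Step 3
Reactants: 3 methyl (R)-2-[(tert-butyldimethylsilyl)oxy]hex-5-enoate
Product: 4 (R)-2-[(tert-butyldimethylsilyl)oxy]-N-methoxy-N-methylhex-5-enamide
Conditions: MeNH(OMe)·HCl, i-PrMgCl, THF, −20 °C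
Reagents that add atoms: N,O-dimethylhydroxylamine hydrochloride, CNOC.Cl
Why: Weinreb amide formation by aminolysis of the ester with the magnesium amide, a reaction type that tolerates α-silyloxy esters without loss of configuration.

Step 4
Reactants: 4 (R)-2-[(tert-butyldimethylsilyl)oxy]-N-methoxy-N-methylhex-5-enamide
Product: 5 (R)-2-[(tert-butyldimethylsilyl)oxy]-N-methoxy-N-methyl-5-oxopentanamide
Conditions: O3, CH2Cl2, −78 °C; PPh3
Reagents that add atoms: ozone, [O-][O+]=O
Why: Ozonolysis with reductive work-up cleaves the only alkene to the C5 aldehyde and leaves amide and silyl ether intact.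

Step 5
Reactants: 6 dimethyl (2-oxopropyl)phosphonate; 7 1-bromo-3-methylbut-2-ene
Product: 8 dimethyl (6-methyl-2-oxohept-5-en-3-yl)phosphonate
Conditions: NaH, THF, 0 °C → rt
Reagents that add atoms: none
Why: C-alkylation (SN2) of the sodium enolate of the β-ketophosphonate with a reactive allylic bromide installs the carbon chain of the C4 substituent.

Step 6
Reactants: 8 dimethyl (6-methyl-2-oxohept-5-en-3-yl)phosphonate
Product: 9 dimethyl (6-hydroxy-6-methyl-2-oxoheptan-3-yl)phosphonate
Conditions: Co(acac)2 (20 mol%), PhSiH3, O2 (1 atm), THF, rt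
Reagents that add atoms: dioxygen, O=O
Why: Mukaiyama hydration (hydrogen-atom transfer to the trisubstituted alkene, then oxygen trapping of the tertiary radical) should give the Markovnikov tertiary alcohol at a stage where no other alkene is present.

Step 7
Reactants: 5 (R)-2-[(tert-butyldimethylsilyl)oxy]-N-methoxy-N-methyl-5-oxopentanamide; 9 dimethyl (6-hydroxy-6-methyl-2-oxoheptan-3-yl)phosphonate
Product: 10 (R,E)-2-[(tert-butyldimethylsilyl)oxy]-6-(3-hydroxy-3-methylbutyl)-N-methoxy-N-methyl-7-oxooct-5-enamide
Conditions: Ba(OH)2·8H2O, THF/H2O (40:1), rt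
Reagents that add atoms: none
Why: Horner–Wadsworth–Emmons olefination with an α-branched β-ketophosphonate under mild barium hydroxide conditions should give the (E)-trisubstituted enone (tether trans to the acetyl group), the geometry the cycloaddition needs.

Step 8
Reactants: 10 (R,E)-2-[(tert-butyldimethylsilyl)oxy]-6-(3-hydroxy-3-methylbutyl)-N-methoxy-N-methyl-7-oxooct-5-enamide
Product: 11 (R,E)-2,7-bis[(tert-butyldimethylsilyl)oxy]-6-{3-[(tert-butyldimethylsilyl)oxy]-3-methylbutyl}-N-methoxy-N-methylocta-5,7-dienamide
Conditions: TBSOTf (2.5 equiv), Et3N, CH2Cl2, −78 → 0 °C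
Reagents that add atoms: tert-butyldimethylsilyl trifluoromethanesulfonate, CC(C)(C)[Si](C)(C)OS(=O)(=O)C(F)(F)F
Why: Soft enolisation of the methyl ketone at its methyl group (kinetic silyl enol ether formation) gives the cross-conjugated 2-silyloxydiene, and the same reagent silylates the tertiary alcohol.

Step 9
Reactants: 11 (R,E)-2,7-bis[(tert-butyldimethylsilyl)oxy]-6-{3-[(tert-butyldimethylsilyl)oxy]-3-methylbutyl}-N-methoxy-N-methylocta-5,7-dienamide
Product: 13 cis-fused decalin C9 ketone with C3 silyl enol ether (Diels–Alder adduct), via triene 12 (not isolated)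
Conditions: CH2=C(CH3)MgBr, THF, −78 → 0 °C; aq. NH4Cl; then PhMe, BHT, 80 °C
Reagents that add atoms: isopropenylmagnesium bromide, C=C(C)[Mg]Br
Why: The Grignard reagent adds once to the Weinreb amide (chelated tetrahedral intermediate) and the quench releases the isopropenyl ketone, i.e. the 1,7,9-decatrien-3-one 12, which on warming undergoes a concerted, asynchronous intramolecular [4+2] cycloaddition between the 2-silyloxydiene (C2=C3–C4=C5) and the enone alkene (C10=C1), forming C1–C2 and C5–C10. The closest known reactions are thermal intramolecular Diels–Alder cyclisations of 1,7,9-decatrien-3-ones and Diels–Alder reactions of 2-silyloxy-1,3-dienes with 2-substituted enones, and the nucleophilic diene terminus C2 is polarity-matched to the electrophilic enone terminus C1. Ring A (C1, C2, C3, C4, C5, C10) closes as the cyclohexene of the cycloaddition itself, and ring B closes at the same moment through the C5–C10 bond as the six-membered carbocycle set by the four-atom tether C6–C9, the fused mode being the only one the tether allows. C5 and C10 are set relative to each other by the endo transition state of the (E)-diene, with the tether carbonyl C9 under the diene and a boat-like tether, which gives the cis ring fusion (C5–H syn to C10–CH3); their absolute sense is relayed from the (R)-C8 centre, whose OTBS group should take the outward pseudo-equatorial site of the forming ring B (anti to the C9=O dipole and clear of the C4 side chain), so that OTBS, C10–CH3 and C5–H end on one face. The step needs endo over exo selectivity and one diene face: the first is secured by the internal ketone activation of the decatrienone, the second by the single α-silyloxy stereocentre next to the dienophile carbonyl, and the isopropenyl ketone is the only activated alkene.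

Step 10
Reactants: 13 cis-fused decalin C9 ketone with C3 silyl enol ether
Product: 14 C9-methylidene decalin with C3 silyl enol ether
Conditions: Tebbe reagent Cp2Ti(μ-CH2)(μ-Cl)AlMe2, pyridine, THF, −40 °C → rt
Reagents that add atoms: Tebbe reagent, C[Al-]1(C)C[Ti](C2C=CC=C2)(C2C=CC=C2)[Cl+]1
Why: Tebbe methylenation is non-basic and effective on hindered ketones, and the only carbonyl present is C9 because C3 is still masked as its silyl enol ether.

Step 11
Reactants: 14 C9-methylidene decalin with C3 silyl enol ether
Product: 15 C3 ketone with quaternary C4 (α-CH3, β-side chain)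
Conditions: TASF, CH3I, THF, −78 → 0 °C
Reagents that add atoms: iodomethane, CI
Why: Fluoride cleaves the silyl enol ether regiospecifically to the C3 enolate, which is methylated at C4 (enolate alkylation); iodomethane should enter on the convex α-face, the face of C5–H, because the β-face is the concave side folded under ring B, so the new methyl is syn to C10–CH3 and the side chain is pushed to the β-face.

Step 12
Reactants: 16 methyl 3-oxobutanoate; 17 malonyl dichloride
Product: 18 methyl 4-hydroxy-6-methyl-2-oxo-2H-pyran-5-carboxylate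
Conditions: Et2O, 0 °C → rt
Reagents that add atoms: none
Why: C-acylation of the β-ketoester by one acid chloride and O-acylation of its enol by the other (acylative pyranone annulation) closes the 4-hydroxy-2-pyranone ring with methyl and ester in the required positions.

Step 13
Reactants: 18 methyl 4-hydroxy-6-methyl-2-oxo-2H-pyran-5-carboxylate
Product: 19 methyl 4-hydroxy-3-iodo-6-methyl-2-oxo-2H-pyran-5-carboxylate
Conditions: NIS, MeCN, rt
Reagents that add atoms: N-iodosuccinimide, O=C1CCC(=O)N1I
Why: Electrophilic iodination takes place at C3, the only free and most nucleophilic ring position of a 4-hydroxy-2-pyranone.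

Step 14
Reactants: 19 methyl 4-hydroxy-3-iodo-6-methyl-2-oxo-2H-pyran-5-carboxylate
Product: 20 methyl 5-iodo-6-methoxy-2-methyl-4-oxo-4H-pyran-3-carboxylate
Conditions: MeOTf, CH2Cl2, rt; aq. NaHCO3
Reagents that add atoms: methyl trifluoromethanesulfonate, COS(=O)(=O)C(F)(F)F
Why: A hard methylating agent attacks the lactone carbonyl oxygen of the neutral 4-hydroxy-2-pyranone (O-methylation), whose 4-OH is hydrogen-bonded to the ester, and loss of a proton gives the 2-methoxy-4-pyranone tautomer.

Step 15
Reactants: 15 C3 ketone with quaternary C4; 20 methyl 5-iodo-6-methoxy-2-methyl-4-oxo-4H-pyran-3-carboxylate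
Product: 22 C9β-pyranonylmethyl decalin C3 ketone, via B-alkyl-9-BBN borane 21 (not isolated)
Conditions: 9-BBN, THF, 50 °C; then 20, Pd(dppf)Cl2 (5 mol%), AsPh3, Cs2CO3, DMF/H2O, rt → 45 °C
Reagents that add atoms: none
Why: 9-BBN hydroborates the exocyclic 1,1-disubstituted alkene anti-Markovnikov faster than it reduces the neopentyl C3 ketone and adds H to C9 from the convex α-face (axial approach, anti to the axial C1 of ring A, with OTBS and C10–CH3 equatorial), so the CH2–B arm is β; B-alkyl Suzuki–Miyaura coupling with the α-iodoenone-type iodide 20 then forms the CH2–pyranone bond with retention.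

Step 16
Reactants: 22 C9β-pyranonylmethyl decalin C3 ketone
Product: 23 C8 alcohol with free tertiary alcohol (diol)
Conditions: HF·pyridine, pyridine, THF, 0 °C → rt
Reagents that add atoms: none
Why: Buffered fluoride desilylation removes both silyl ethers and should spare the acid-sensitive 2-methoxy-4-pyranone and the methyl ester.

Step 17
Reactants: 23 C8 alcohol with free tertiary alcohol
Product: 24 C3,C8-diketone with free tertiary alcohol
Conditions: Dess–Martin periodinane, NaHCO3, CH2Cl2, rt
Reagents that add atoms: none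
Why: Dess–Martin oxidation converts the only secondary alcohol to the C8 ketone under neutral conditions that should not epimerise the adjacent C9 centre; the tertiary alcohol cannot react.

Step 18
Reactants: 24 C3,C8-diketone with free tertiary alcohol
Product: 25 C8-methylidene C3 ketone with free tertiary alcohol
Conditions: Zn, CH2Br2, TiCl4, THF/CH2Cl2, 0 °C → rt
Reagents that add atoms: dibromomethane, BrCBr
Why: Takai–Lombardo methylenation is non-basic (no epimerisation at C9) and sterically discriminating, so the C8 ketone should react in preference to the C3 ketone flanked by quaternary C4, and esters are not attacked.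

Step 19
Reactants: 25 C8-methylidene C3 ketone with free tertiary alcohol
Product: 26 tertiary formate C3 ketone
Conditions: HCO2Ac, pyridine, DMAP (cat.), CH2Cl2, 0 °C → rt
Reagents that add atoms: acetic formic anhydride, CC(=O)OC=O
Why: Acyl transfer from the mixed anhydride delivers the formyl group selectively (formylation), and the tertiary alcohol is the only hydroxyl present because C3 is still a ketone.

Step 20
Reactants: 26 tertiary formate C3 ketone
Product: 27 target (3S,4R,5R,9S,10S)
Conditions: (R)-2-methyl-CBS-oxazaborolidine (20 mol%), catecholborane, PhMe, −78 → −40 °C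
Reagents that add atoms: none
Why: Corey–Bakshi–Shibata reduction differentiates the quaternary C4 flank from the C2 methylene flank and the (R)-catalyst should deliver hydride to the α-face (also the convex face) to give the (3S)-alcohol with β-OH, while catecholborane at low temperature leaves formate, exocyclic alkene, ester and pyranone untouched.

## Compound list

1 | methyl (R)-oxirane-2-carboxylate (methyl (R)-glycidate) | COC(=O)[C@H]1CO1 | starting material
2 | methyl (R)-2-hydroxyhex-5-enoate | COC(=O)[C@H](O)CCC=C | intermediate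
3 | methyl (R)-2-[(tert-butyldimethylsilyl)oxy]hex-5-enoate | COC(=O)[C@H](O[Si](C)(C)C(C)(C)C)CCC=C | intermediate
4 | (R)-2-[(tert-butyldimethylsilyl)oxy]-N-methoxy-N-methylhex-5-enamide | CON(C)C(=O)[C@H](O[Si](C)(C)C(C)(C)C)CCC=C | intermediate
5 | (R)-2-[(tert-butyldimethylsilyl)oxy]-N-methoxy-N-methyl-5-oxopentanamide | CON(C)C(=O)[C@H](O[Si](C)(C)C(C)(C)C)CCC=O | intermediate
6 | dimethyl (2-oxopropyl)phosphonate | COP(=O)(OC)CC(C)=O | starting material
7 | 1-bromo-3-methylbut-2-ene (prenyl bromide) | CC(C)=CCBr | starting material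
8 | dimethyl (6-methyl-2-oxohept-5-en-3-yl)phosphonate (racemic) | COP(=O)(OC)C(CC=C(C)C)C(C)=O | intermediate
9 | dimethyl (6-hydroxy-6-methyl-2-oxoheptan-3-yl)phosphonate (racemic) | COP(=O)(OC)C(CCC(C)(C)O)C(C)=O | intermediate
10 | (R,E)-2-[(tert-butyldimethylsilyl)oxy]-6-(3-hydroxy-3-methylbutyl)-N-methoxy-N-methyl-7-oxooct-5-enamide | CON(C)C(=O)[C@H](O[Si](C)(C)C(C)(C)C)CC/C=C(\CCC(C)(C)O)C(C)=O | intermediate
11 | (R,E)-2,7-bis[(tert-butyldimethylsilyl)oxy]-6-{3-[(tert-butyldimethylsilyl)oxy]-3-methylbutyl}-N-methoxy-N-methylocta-5,7-dienamide | CON(C)C(=O)[C@H](O[Si](C)(C)C(C)(C)C)CC/C=C(\CCC(C)(C)O[Si](C)(C)C(C)(C)C)C(O[Si](C)(C)C(C)(C)C)=C | intermediate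
12 | (4R,7E)-4,9-bis[(tert-butyldimethylsilyl)oxy]-8-{3-[(tert-butyldimethylsilyl)oxy]-3-methylbutyl}-2-methyldeca-1,7,9-trien-3-one (triene) | C=C(C)C(=O)[C@H](O[Si](C)(C)C(C)(C)C)CC/C=C(\CCC(C)(C)O[Si](C)(C)C(C)(C)C)C(O[Si](C)(C)C(C)(C)C)=C | intermediate
13 | cis-fused decalin: C9 ketone, C8α-OTBS, C10α-CH3, C5α-H, C3=C4 enol ether with C3-OTBS, C4 bearing the 3-(TBS-oxy)-3-methylbutyl chain | O=C1[C@H](O[Si](C)(C)C(C)(C)C)CC[C@H]2C(CCC(C)(C)O[Si](C)(C)C(C)(C)C)=C(O[Si](C)(C)C(C)(C)C)CC[C@@]12C | intermediate
14 | as 13 with C9=CH2 in place of the C9 ketone | C=C1[C@H](O[Si](C)(C)C(C)(C)C)CC[C@H]2C(CCC(C)(C)O[Si](C)(C)C(C)(C)C)=C(O[Si](C)(C)C(C)(C)C)CC[C@@]12C | intermediate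
15 | cis-decalin: C3 ketone, C4 quaternary (α-CH3, β-3-(TBS-oxy)-3-methylbutyl), C8α-OTBS, C9=CH2, C10α-CH3, C5α-H | C=C1[C@H](O[Si](C)(C)C(C)(C)C)CC[C@H]2[C@@](C)(CCC(C)(C)O[Si](C)(C)C(C)(C)C)C(=O)CC[C@@]12C | intermediate
16 | methyl 3-oxobutanoate (methyl acetoacetate) | CC(=O)CC(=O)OC | starting material
17 | malonyl dichloride | O=C(Cl)CC(=O)Cl | starting material
18 | methyl 4-hydroxy-6-methyl-2-oxo-2H-pyran-5-carboxylate | COC(=O)C1=C(C)OC(=O)C=C1O | intermediate
19 | methyl 4-hydroxy-3-iodo-6-methyl-2-oxo-2H-pyran-5-carboxylate | COC(=O)C1=C(C)OC(=O)C(I)=C1O | intermediate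
20 | methyl 5-iodo-6-methoxy-2-methyl-4-oxo-4H-pyran-3-carboxylate | COC(=O)c1c(C)oc(OC)c(I)c1=O | intermediate
21 | as 15 with C9α-H and C9β-CH2–B(9-borabicyclo[3.3.1]nonan-9-yl) | CC(C)(C)[Si](C)(C)O[C@@H]1CC[C@H]2[C@@](C)(CCC(C)(C)O[Si](C)(C)C(C)(C)C)C(=O)CC[C@@]2(C)[C@H]1CB1C2CCCC1CCC2 | intermediate
22 | as 21 with the pyranone (6-methoxy-2-methyl-3-methoxycarbonyl-4-oxo-4H-pyran-5-yl) in place of boron on the C9β-CH2 group | CC(C)(C)[Si](C)(C)O[C@@H]1CC[C@H]2[C@@](C)(CCC(C)(C)O[Si](C)(C)C(C)(C)C)C(=O)CC[C@@]2(C)[C@H]1Cc1c(OC)oc(C)c(C(=O)OC)c1=O | intermediate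
23 | as 22 with C8α-OH and free tertiary alcohol (diol) | O[C@@H]1CC[C@H]2[C@@](C)(CCC(C)(C)O)C(=O)CC[C@@]2(C)[C@H]1Cc1c(OC)oc(C)c(C(=O)OC)c1=O | intermediate
24 | C3,C8-diketone with free tertiary alcohol | O=C1CC[C@H]2[C@@](C)(CCC(C)(C)O)C(=O)CC[C@@]2(C)[C@H]1Cc1c(OC)oc(C)c(C(=O)OC)c1=O | intermediate
25 | C8-methylidene C3 ketone with free tertiary alcohol | C=C1CC[C@H]2[C@@](C)(CCC(C)(C)O)C(=O)CC[C@@]2(C)[C@H]1Cc1c(OC)oc(C)c(C(=O)OC)c1=O | intermediate
26 | C8-methylidene C3 ketone, tertiary formate | C=C1CC[C@H]2[C@@](C)(CCC(C)(C)OC=O)C(=O)CC[C@@]2(C)[C@H]1Cc1c(OC)oc(C)c(C(=O)OC)c1=O | intermediate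
27 | target: methyl 5-{[(3S,4R,5R,9S,10S)-4-(3-formyloxy-3-methylbutyl)-3-hydroxy-4,10-dimethyl-8-methylidene-decalin-9-yl]methyl}-6-methoxy-2-methyl-4-oxo-4H-pyran-3-carboxylate (decalin numbering as in the overview) | C=C1CC[C@H]2[C@@](C)(CCC(C)(C)OC=O)[C@@H](O)CC[C@@]2(C)[C@H]1Cc1c(OC)oc(C)c(C(=O)OC)c1=O | target

## Step count and risks

Total step count: 20. Longest linear sequence: 15 steps (steps 1–4, 7–11, 15–20).

Most likely to fail:

1. Step 9. The exo (trans-fused) mode or the other diene face may compete, eroding endo or facial selectivity, and the silyl dienol ether may hydrolyse before ring closure. Fallback (anionic double Michael addition): setting out from 11, the Grignard addition of step 9 is worked up cold to give 12, whose silyl dienol ether is cleaved selectively (TBAF/AcOH, THF, −40 °C) to the bis-enone F1. LiHMDS (THF, −78 °C) should deprotonate the methyl ketone, and the lithium-chelated cross-conjugated dienolate should close both rings by an intramolecular double Michael addition (C2 to C1, then C10 to C5) to the bicyclic lithium enolate F2. This is silylated in the flask with TBSOTf and comes back to the route at 13.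

2. Step 11. Alkylation may occur on the concave face (giving the C4 epimer) or on oxygen. Fallback (the two C4 substituents are introduced in the opposite order, so that concave-face attack becomes the productive one): setting out from 5 and 6, methylation of 6 (NaH, CH3I) gives the phosphonate F3, and Horner–Wadsworth–Emmons reaction with 5 gives the C4-methyl enone F4. Silylation as in step 8 gives the dienol ether F5. Isopropenylmagnesium bromide, then heating as in step 9, gives the triene F6 and from it the C4-methyl adduct F7. Tebbe methylenation gives the methylidene compound F8. Acid-catalysed Mukaiyama–Michael addition of the silyl enol ether to methyl vinyl ketone (Tf2NH cat., CH2Cl2, −78 °C) gives the 1,5-diketone F9. CH3MgBr/CeCl3 adds to the unhindered methyl ketone only, giving the tertiary alcohol F10, and silylation (TBSOTf, 2,6-lutidine) comes back to the route at 15.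

3. Step 15. Hydroboration of the hindered exocyclic alkene may be slow, with competing reduction of the C3 ketone, or the borane may be lost by protodeboronation during coupling. Fallback (conjugate addition of the nucleophilic hydroxypyranone instead of cross-coupling): setting out from 15, HF·pyridine gives the allylic alcohol diol F11, and MnO2 oxidises the allylic C8 alcohol to the α-methylidene ketone F12. Base-catalysed Michael addition of the 4-hydroxy-2-pyranone 18 through its C3 (Et3N, MeCN, rt) gives the adduct F13, with C9 set by protonation of the enolate on the convex face and by equilibration to the equatorial CH2 group. O-Methylation with MeOTf as in step 14 comes back to the route at 24.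

## Further compounds

F1 | step 9 | (4R,7E)-4-[(tert-butyldimethylsilyl)oxy]-8-{3-[(tert-butyldimethylsilyl)oxy]-3-methylbutyl}-2-methyldeca-1,7-diene-3,9-dione (bis-enone) | C=C(C)C(=O)[C@H](O[Si](C)(C)C(C)(C)C)CC/C=C(\CCC(C)(C)O[Si](C)(C)C(C)(C)C)C(C)=O
F2 | step 9 | lithium C3 enolate corresponding to 13 | O=C1[C@H](O[Si](C)(C)C(C)(C)C)CC[C@H]2C(CCC(C)(C)O[Si](C)(C)C(C)(C)C)=C(O[Li])CC[C@@]12C
F3 | step 11 | dimethyl (3-oxobutan-2-yl)phosphonate | COP(=O)(OC)C(C)C(C)=O
F4 | step 11 | (R,E)-2-[(tert-butyldimethylsilyl)oxy]-N-methoxy-N,6-dimethyl-7-oxooct-5-enamide | CON(C)C(=O)[C@H](O[Si](C)(C)C(C)(C)C)CC/C=C(\C)C(C)=O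
F5 | step 11 | (R,E)-2,7-bis[(tert-butyldimethylsilyl)oxy]-N-methoxy-N,6-dimethylocta-5,7-dienamide | CON(C)C(=O)[C@H](O[Si](C)(C)C(C)(C)C)CC/C=C(\C)C(O[Si](C)(C)C(C)(C)C)=C
F6 | step 11 | (4R,7E)-4,9-bis[(tert-butyldimethylsilyl)oxy]-2,8-dimethyldeca-1,7,9-trien-3-one | C=C(C)C(=O)[C@H](O[Si](C)(C)C(C)(C)C)CC/C=C(\C)C(O[Si](C)(C)C(C)(C)C)=C
F7 | step 11 | analogue of 13 with CH3 at C4 | O=C1[C@H](O[Si](C)(C)C(C)(C)C)CC[C@H]2C(C)=C(O[Si](C)(C)C(C)(C)C)CC[C@@]12C
F8 | step 11 | analogue of 14 with CH3 at C4 | C=C1[C@H](O[Si](C)(C)C(C)(C)C)CC[C@H]2C(C)=C(O[Si](C)(C)C(C)(C)C)CC[C@@]12C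
F9 | step 11 | C3 ketone with quaternary C4 (α-CH3, β-3-oxobutyl), C8α-OTBS, C9=CH2 | C=C1[C@H](O[Si](C)(C)C(C)(C)C)CC[C@H]2[C@@](C)(CCC(C)=O)C(=O)CC[C@@]12C
F10 | step 11 | analogue of 15 with free tertiary alcohol | C=C1[C@H](O[Si](C)(C)C(C)(C)C)CC[C@H]2[C@@](C)(CCC(C)(C)O)C(=O)CC[C@@]12C
F11 | step 15 | analogue of 15 with C8α-OH and free tertiary alcohol | C=C1[C@H](O)CC[C@H]2[C@@](C)(CCC(C)(C)O)C(=O)CC[C@@]12C
F12 | step 15 | C9-methylidene C3,C8-diketone with free tertiary alcohol | C=C1C(=O)CC[C@H]2[C@@](C)(CCC(C)(C)O)C(=O)CC[C@@]12C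
F13 | step 15 | analogue of 24 with the 4-hydroxy-2-pyranone form of the heterocycle | O=C1CC[C@H]2[C@@](C)(CCC(C)(C)O)C(=O)CC[C@@]2(C)[C@H]1CC1=C(O)C(C(=O)OC)=C(C)OC1=O
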